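Ring atoms are numbered as in the target 17 throughout (O1, C2, C3, C4, C5; C3 carries the hydroxyl), also for the dihydrofuran intermediates. Ar = 4‑(benzyloxy)‑3‑methoxyphenyl.

## The problem

Compound 17 is a 2,5‑diaryl‑3,4‑dimethyloxolane: two C6–C3 units joined at C3–C4 and bridged by O1 between the benzylic carbons C2 and C5, with a tertiary hydroxyl on C3. All four ring carbons are stereocentres (2R,3S,4R,5R). The four carbon substituents (aryl on C2, methyl on C3, methyl on C4, aryl on C5) lie on one face, and the C3 hydroxyl and the hydrogens on C2, C4 and C5 on the other, so every vicinal pair is in its less stable cis arrangement and nothing can be left to equilibration. Without the hydroxyl the molecule would be meso, so absolute control must tell C3 from C4, which no symmetric addition to a symmetric precursor can do. C3 is a fully substituted carbinol between two stereocentres and is the most hindered atom. The para‑oxygenated benzylic bonds C2–O1 and C5–O1 ionise under protic or Lewis acid (epimerisation towards trans isomers), an oxocarbenium ion at C2 next to the C3 carbinol invites a 1,2‑methyl shift, any 2,3‑dihydrofuran‑3‑ol aromatises by loss of water, and the free phenols are oxidisable. The feature the plan uses: H on C2 and OH on C3 are cis to each other and trans to the C4 methyl and C5 aryl groups, and C3 is β to O1. That is exactly what a syn addition of H–B across a C2=C3 enol ether bond, from the face left open by the C4 and C5 substituents, gives after oxidation.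

## Retrosynthesis

17 from 16: the two phenol O–H bonds are masked as benzyl ethers. Every earlier step is basic, organometallic or oxidative, which benzyl ethers tolerate, and they leave last under neutral hydrogenolysis. Nothing stereochemical is asked of this step.

16 from 14 (key cut): C2–H and C3–O are removed together, which leads back to the tetrasubstituted enol ether 14. The neighbouring cut, C4–H and C5–H (hydrogenation of a 2,3‑dihydrofuran‑3‑ol), would carry a tertiary allylic alcohol that is one dehydration from a furan. Cutting C2–aryl or C2–H on the saturated ring needs an oxocarbenium ion at C2 beside the carbinol under Lewis acid. Hydroboration needs neither acid nor a carbinol carried through the route. 14 has two stereocentres instead of four, no quaternary carbon and no hydroxyl. The forward step must put boron on C3 and must come from the face opposite the cis C4 methyl and C5 aryl groups.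

14 from 12 and 13: the C2–aryl bond is cut at the sp2 carbon. The usual alternative, aryllithium addition to a lactone and acid dehydration of the hemiketal, exposes the benzylic C5–O1 bond to acid. A Suzuki–Miyaura coupling of the lactone‑derived ketene acetal phosphate 12 with boronic acid 13 uses base only. The forward reaction must couple at a hindered, fully substituted vinylic carbon.

12 from 10, 10 from 8: the O–P bond and then the C3–CH3 bond are cut. C3 becomes sp2 in 12, so its configuration in 10 does not matter and a plain enolate methylation of lactone 8 suffices. 8 keeps only the two stereocentres C4 and C5.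

8 from 6, 6 from 4: the lactone carbonyl C2 is traced to the terminal alkene carbon of 4 through the 1,4‑diol 6 (anti‑Markovnikov hydroboration, then oxidative lactonisation). No stereocentre is made or touched.

4 from 1 and 2: the C4–C5 bond is cut. The cis C4/C5 relation on the ring is a syn homoallylic alcohol, the product of a (Z)‑crotylboration of aldehyde 1 with boronate 2. One catalytic step sets both centres and the absolute configuration, and all later centres are relayed from them.

## Roads not taken

Alternative 1: the most obvious plan carries the carbinol from the start. An aldol‑derived hydroxy lactone A1 takes up the aryllithium at the lactone carbonyl to give lactol A2, and the oxocarbenium ion at C2 is reduced with Et3SiH/BF3·OEt2. It was set aside for three reasons: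
- the ion at C2 sits beside the fully substituted C3 carbinol, so a 1,2‑methyl shift or neighbouring‑oxygen participation competes with hydride capture;
- BF3 ionises the para‑oxygenated C5–O1 bond, which drives the ring towards trans isomers;
- the hydride must enter cis to the C3 oxygen against an unclear steric bias (methyl versus protected hydroxyl), and the tertiary alcohol must be protected over several steps.

The chosen plan makes C2–H and C3–OH in one base‑only step.

Alternative 2: use the hidden symmetry. Furan A3 (two steps from a 4‑oxygenated propiophenone by oxidative enolate dimerisation and Paal–Knorr cyclisation) is hydrogenated from one face to the meso all‑cis oxolane A4, which is the benzyl‑protected target minus one oxygen. The forward key step would be hydroxylation of one of the two enantiotopic tertiary C–H bonds with retention, by a cytochrome P450 monooxygenase or a dioxirane. It was set aside because the benzylic C–H bonds next to O1 are weaker and more exposed than the tertiary ones, and no reagent or enzyme class is known to select the tertiary C–H on this substrate type. Symmetric additions (hydrogenation, epoxidation, dihydroxylation) keep the mirror plane. The chosen plan keeps the same "all hydrogens to one face of a flat ring" logic but does it in two controlled stages from a non‑symmetric precursor.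

Alternative 3: convergent union at the most hindered bond, C3–C4. The enolate of 1‑Ar‑propan‑1‑one adds to the (R)‑α‑silyloxy ketone A5 to give aldol A6. Cyclodehydration gives the dihydrofuranol A7, and hydroxyl‑directed hydrogenation of C4=C5 finishes the array. It was set aside for three reasons:
- chelation control (Cram chelate) puts the incoming carbon on the wrong side and gives the C3 epimer, so the less dependable Felkin–Anh mode at a ketone would be needed;
- A6 is a tertiary β‑hydroxy ketone prone to retro‑aldol cleavage;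
- A7 aromatises to furan A3 by loss of water under the acid needed to form it.

The chosen route has no intermediate that a single dehydration turns into an arene, and its absolute configuration comes from a catalytic step with close precedent.

Key step: step 7

Remark on the chemistry: 1, 2 and 13 are taken as purchased. The (R)‑phosphoric acid of step 1 is assumed to direct the crotyl group to the Re face of 1, as with other aromatic aldehydes; if the sense proves opposite, the (S)‑acid is used without other change.

## Route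

Step 1
Reactants: 1 4‑(benzyloxy)‑3‑methoxybenzaldehyde; 2 (Z)‑crotylboronic acid pinacol ester
Product: 4 (1R,2S)‑1‑Ar‑2‑methylbut‑3‑en‑1‑ol, via homoallylic pinacol borate 3 (not isolated)
Conditions: (R)‑3,3′‑bis(2,4,6‑triisopropylphenyl)‑1,1′‑binaphthyl‑2,2′‑diyl hydrogen phosphate [(R)‑TRIP] (5 mol %), toluene, 4 Å MS, −30 °C; then aq. NaHCO3
Reagents that add atoms: none
Why: Chiral phosphoric acid‑catalysed crotylboration through a closed chair (Zimmerman–Traxler) transition state: the (Z)‑boronate gives the syn C4/C5 pair, the 3,3′‑aryl groups of the acid select the Re face of 1, and the alcohol stays masked as borate 3 until the basic work‑up.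

Step 2
Reactants: 4 (1R,2S)‑1‑Ar‑2‑methylbut‑3‑en‑1‑ol
Product: 6 (1R,2S)‑1‑Ar‑2‑methylbutane‑1,4‑diol, via bis(9‑BBN) adduct 5 (not isolated)
Conditions: 9‑BBN (2.2 equiv), THF, 0 °C → rt; then 3 M NaOH, 30 % H2O2, 0 °C → rt
Reagents that add atoms: hydrogen peroxide, OO
Why: Anti‑Markovnikov hydroboration–oxidation of the monosubstituted alkene; the bulky borane goes only to the terminal carbon, the second equivalent is taken up by the hydroxyl and removed in the same oxidation, and no stereocentre is touched.

Step 3
Reactants: 6 (1R,2S)‑1‑Ar‑2‑methylbutane‑1,4‑diol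
Product: 8 (4S,5R)‑5‑Ar‑4‑methyldihydrofuran‑2(3H)‑one, via lactol 7 (not isolated)
Conditions: TEMPO (0.2 equiv), PhI(OAc)2 (2.5 equiv), CH2Cl2, rt
Reagents that add atoms: none
Why: Oxoammonium oxidation is fastest at the primary alcohol; the hydroxy aldehyde closes to lactol 7, which is oxidised again (oxidative lactonisation of a 1,4‑diol); C4 and C5 are untouched and the medium is only weakly acidic.

Step 4
Reactants: 8 (4S,5R)‑5‑Ar‑4‑methyldihydrofuran‑2(3H)‑one
Product: 10 (3S,4S,5R)‑5‑Ar‑3,4‑dimethyldihydrofuran‑2(3H)‑one (major C3 epimer), via lithium enolate 9 (not isolated)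
Conditions: LiN(i‑Pr)2 (1.1 equiv), THF, −78 °C; MeI (3 equiv), −78 → −40 °C
Reagents that add atoms: iodomethane, CI
Why: Lactone enolate alkylation; the methyl group enters anti to the C4 methyl, but either C3 epimer serves because C3 becomes sp2 in step 5.

Step 5
Reactants: 10 (3S,4S,5R)‑5‑Ar‑3,4‑dimethyldihydrofuran‑2(3H)‑one
Product: 12 (4S,5R)‑5‑Ar‑3,4‑dimethyl‑4,5‑dihydrofuran‑2‑yl diphenyl phosphate, via potassium enolate 11 (not isolated)
Conditions: KN(SiMe3)2 (1.3 equiv), THF/DMPU (9:1), −78 °C; ClP(O)(OPh)2 (1.4 equiv), −78 → −30 °C; cold dilute aq. NH3 work‑up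
Reagents that add atoms: diphenyl chlorophosphate, O=P(Cl)(Oc1ccccc1)Oc1ccccc1
Why: O‑Phosphorylation of the potassium enolate gives the cyclic ketene acetal phosphate; the polar cosolvent favours attack at oxygen, and the basic medium leaves C4 and the benzylic C5 unchanged.

Step 6
Reactants: 12 (4S,5R)‑5‑Ar‑3,4‑dimethyl‑4,5‑dihydrofuran‑2‑yl diphenyl phosphate; 13 [4‑(benzyloxy)‑3‑methoxyphenyl]boronic acid
Product: 14 (2R,3S)‑2,5‑bis(Ar)‑3,4‑dimethyl‑2,3‑dihydrofuran
Conditions: Pd(PPh3)4 (5 mol %), 13 (1.5 equiv), 2 M aq. Na2CO3, DME, 70 °C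
Reagents that add atoms: none
Why: Suzuki–Miyaura coupling of a lactone‑derived ketene acetal phosphate (oxidative addition of zerovalent palladium into the vinylic C–O bond, transmetalation, reductive elimination) forms the C2–aryl bond; no stereocentre is involved and no acid is present.

Step 7
Reactants: 14 (2R,3S)‑2,5‑bis(Ar)‑3,4‑dimethyl‑2,3‑dihydrofuran
Product: 16 (2R,3S,4R,5R)‑2,5‑bis(Ar)‑3,4‑dimethyltetrahydrofuran‑3‑ol, via tertiary alkylborane 15 (not isolated)
Conditions: BH3·SMe2 (2 equiv), THF, 0 °C → rt; then 3 M NaOH, 30 % H2O2, 0 °C → rt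
Reagents that add atoms: hydrogen peroxide, OO
Why: Hydroboration–oxidation: BH3 adds across the C2=C3 enol ether bond in a concerted four‑centre syn addition, boron to C3 and hydrogen to C2. The closest known reaction type is the hydroboration–oxidation of 1‑aryl glycals and 2,3‑dihydrofurans, which places boron β to the ring oxygen. Regioselectivity is secured twice, because O1 makes C3 the nucleophilic enol ether carbon and C3 is also the non‑benzylic end of the styrene‑like unit. Facial selectivity is secured by the cis C4 methyl and C5 aryl groups, which together close one face of the nearly flat ring, so boron and hydrogen arrive on the other. C3 is thus set by the adjacent C4 methyl, and C2 by the syn delivery of hydrogen, which pushes the C2 aryl group onto the face of the other three carbon substituents. Alkaline peroxide turns the C–B bond of 15 into C–O with retention (1,2‑shift of carbon from boron to oxygen), so the hydroxyl ends cis to H on C2 and trans to both methyl and both aryl groups. No ring is closed in this step. The conditions are never acidic, so the benzylic C–O bonds are not ionised and the all‑cis array, which equilibration would destroy, is kept.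

Step 8
Reactants: 16 (2R,3S,4R,5R)‑2,5‑bis(Ar)‑3,4‑dimethyltetrahydrofuran‑3‑ol
Product: 17 (2R,3S,4R,5R)‑2,5‑bis(4‑hydroxy‑3‑methoxyphenyl)‑3,4‑dimethyltetrahydrofuran‑3‑ol
Conditions: H2 (1 atm), 10 % Pd/C, EtOAc, rt, stopped after two equivalents of H2
Reagents that add atoms: none
Why: Neutral catalytic hydrogenolysis of the two aryl benzyl ethers; the ring C–O bonds are dialkyl benzylic ethers that cleave much more slowly, and no stereocentre is affected.

## Compound list

1 | 4‑(benzyloxy)‑3‑methoxybenzaldehyde | O=Cc1ccc(OCc2ccccc2)c(OC)c1 | starting material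
2 | 2‑[(2Z)‑but‑2‑en‑1‑yl]‑4,4,5,5‑tetramethyl‑1,3,2‑dioxaborolane | C/C=C\CB1OC(C)(C)C(C)(C)O1 | starting material
3 | 2‑{[(1R,2S)‑1‑[4‑(benzyloxy)‑3‑methoxyphenyl]‑2‑methylbut‑3‑en‑1‑yl]oxy}‑4,4,5,5‑tetramethyl‑1,3,2‑dioxaborolane | CC1(C)OB(O[C@@H](c2ccc(OCc3ccccc3)c(OC)c2)[C@@H](C)C=C)OC1(C)C | intermediate (not isolated)
4 | (1R,2S)‑1‑[4‑(benzyloxy)‑3‑methoxyphenyl]‑2‑methylbut‑3‑en‑1‑ol | O[C@@H](c1ccc(OCc2ccccc2)c(OC)c1)[C@@H](C)C=C | intermediate
5 | 9‑{[(1R,2S)‑4‑(9‑borabicyclo[3.3.1]nonan‑9‑yl)‑1‑[4‑(benzyloxy)‑3‑methoxyphenyl]‑2‑methylbutyl]oxy}‑9‑borabicyclo[3.3.1]nonane | B1(C2CCCC1CCC2)O[C@@H](c1ccc(OCc2ccccc2)c(OC)c1)[C@@H](C)CCB1C2CCCC1CCC2 | intermediate (not isolated)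
6 | (1R,2S)‑1‑[4‑(benzyloxy)‑3‑methoxyphenyl]‑2‑methylbutane‑1,4‑diol | O[C@@H](c1ccc(OCc2ccccc2)c(OC)c1)[C@@H](C)CCO | intermediate
7 | (4S,5R)‑5‑[4‑(benzyloxy)‑3‑methoxyphenyl]‑4‑methyltetrahydrofuran‑2‑ol (both anomers) | OC1O[C@@H](c2ccc(OCc3ccccc3)c(OC)c2)[C@@H](C)C1 | intermediate (not isolated)
8 | (4S,5R)‑5‑[4‑(benzyloxy)‑3‑methoxyphenyl]‑4‑methyldihydrofuran‑2(3H)‑one | O=C1O[C@@H](c2ccc(OCc3ccccc3)c(OC)c2)[C@@H](C)C1 | intermediate
9 | lithium (4S,5R)‑5‑[4‑(benzyloxy)‑3‑methoxyphenyl]‑4‑methyl‑4,5‑dihydrofuran‑2‑olate | [Li+].[O-]C1=C[C@H](C)[C@H](c2ccc(OCc3ccccc3)c(OC)c2)O1 | intermediate (not isolated)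
10 | (3S,4S,5R)‑5‑[4‑(benzyloxy)‑3‑methoxyphenyl]‑3,4‑dimethyldihydrofuran‑2(3H)‑one (major; the C3 epimer is carried along) | O=C1O[C@@H](c2ccc(OCc3ccccc3)c(OC)c2)[C@@H](C)[C@@H]1C | intermediate
11 | potassium (4S,5R)‑5‑[4‑(benzyloxy)‑3‑methoxyphenyl]‑3,4‑dimethyl‑4,5‑dihydrofuran‑2‑olate | [K+].[O-]C1=C(C)[C@H](C)[C@H](c2ccc(OCc3ccccc3)c(OC)c2)O1 | intermediate (not isolated)
12 | (4S,5R)‑5‑[4‑(benzyloxy)‑3‑methoxyphenyl]‑3,4‑dimethyl‑4,5‑dihydrofuran‑2‑yl diphenyl phosphate | O=P(Oc1ccccc1)(Oc1ccccc1)OC1=C(C)[C@H](C)[C@H](c2ccc(OCc3ccccc3)c(OC)c2)O1 | intermediate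
13 | [4‑(benzyloxy)‑3‑methoxyphenyl]boronic acid | OB(O)c1ccc(OCc2ccccc2)c(OC)c1 | starting material
14 | (2R,3S)‑2,5‑bis[4‑(benzyloxy)‑3‑methoxyphenyl]‑3,4‑dimethyl‑2,3‑dihydrofuran | COc1cc(C2=C(C)[C@H](C)[C@H](c3ccc(OCc4ccccc4)c(OC)c3)O2)ccc1OCc1ccccc1 | intermediate
15 | [(2S,3R,4S,5R)‑2,5‑bis[4‑(benzyloxy)‑3‑methoxyphenyl]‑3,4‑dimethyltetrahydrofuran‑3‑yl]borane (same spatial arrangement as 16; the descriptors differ because boron ranks below carbon) | COc1cc([C@H]2O[C@@H](c3ccc(OCc4ccccc4)c(OC)c3)[C@@H](C)[C@]2(C)B)ccc1OCc1ccccc1 | intermediate (not isolated)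
16 | (2R,3S,4R,5R)‑2,5‑bis[4‑(benzyloxy)‑3‑methoxyphenyl]‑3,4‑dimethyltetrahydrofuran‑3‑ol | COc1cc([C@H]2O[C@@H](c3ccc(OCc4ccccc4)c(OC)c3)[C@@H](C)[C@]2(C)O)ccc1OCc1ccccc1 | intermediate
17 | (2R,3S,4R,5R)‑2,5‑bis(4‑hydroxy‑3‑methoxyphenyl)‑3,4‑dimethyltetrahydrofuran‑3‑ol | COc1cc([C@H]2O[C@@H](c3ccc(O)c(OC)c3)[C@@H](C)[C@]2(C)O)ccc1O | target

## Step count and least certain steps

Total step count: 8. Longest linear sequence: 8 steps (1 to 17); 2 and 13 enter as purchased building blocks.

Step 7 (key step). The tetrasubstituted, aryl‑conjugated enol ether may hydroborate slowly. If warming is needed, ring opening by β‑elimination of the β‑alkoxyborane or leakage to the hindered face can compete. Fallback: from 14, dimethyldioxirane (acetone/CH2Cl2, −78 °C) epoxidises the enol ether on the same open face to give the epoxide (1S,3R,4R,5S)‑1,3‑bis(Ar)‑4,5‑dimethyl‑2,6‑dioxabicyclo[3.1.0]hexane F1. i‑Bu2AlH (CH2Cl2, −78 °C) then ionises the acetal C2–O bond and delivers hydride from the aluminium‑bound C3 oxygen, that is cis to it, as in the cis opening of glycal epoxides by aluminium reagents. This gives 16, where the route is rejoined.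

Step 6. Hydrolysis of the five‑membered ketene acetal phosphate by the aqueous base may outrun oxidative addition into the hindered, fully substituted vinylic C–O bond, and the electron‑rich boronic acid may protodeboronate. Fallback: from 10, the aryllithium made from 1‑(benzyloxy)‑4‑bromo‑2‑methoxybenzene and n‑BuLi (THF, −78 °C) adds to the lactone carbonyl to give the hemiketal (3S,4S,5R)‑2,5‑bis(Ar)‑3,4‑dimethyltetrahydrofuran‑2‑ol F2. Dehydration under basic conditions (MsCl, Et3N, CH2Cl2, 0 °C) gives 14, where the route is rejoined. This detour also covers a failure of the O‑phosphorylation in step 5.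

Step 3. Oxidation at the electron‑rich secondary benzylic alcohol may compete before the lactol closes, which leads to over‑oxidation. Fallback: from 4, an aldehyde‑selective Wacker oxidation of the terminal alkene (PdCl2(PhCN)2, CuCl2, AgNO2, O2, t‑BuOH/MeNO2, rt) gives lactol 7 directly, with no primary/secondary diol to discriminate. Ag2CO3 on Celite (benzene, reflux) oxidises 7 to 8, where the route is rejoined. This detour replaces steps 2 and 3 and forms no compound outside the list (F0).

Step 1. Enantiofacial discrimination may be eroded by uncatalysed background addition to the slow, electron‑rich aldehyde. Fallback: from 1, NaBH4 (MeOH, 0 °C) gives [4‑(benzyloxy)‑3‑methoxyphenyl]methanol F3. A ruthenium‑catalysed hydrohydroxyalkylation of butadiene (RuH2(CO)(PPh3)3, SEGPHOS, a TADDOL‑derived phosphoric acid, butadiene, THF, 95 °C; ligand and acid enantiomers chosen for the (1R,2S) product) crotylates it syn‑selectively from the alcohol oxidation level. This gives 4, where the route is rejoined.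

## Further compounds

F1 | step 7 | (1S,3R,4R,5S)‑1,3‑bis[4‑(benzyloxy)‑3‑methoxyphenyl]‑4,5‑dimethyl‑2,6‑dioxabicyclo[3.1.0]hexane (oxirane oxygen trans to the C3 aryl and C4 methyl groups) | COc1cc([C@]32O[C@@H](c4ccc(OCc5ccccc5)c(OC)c4)[C@@H](C)[C@]2(C)O3)ccc1OCc1ccccc1
F2 | step 6 | (3S,4S,5R)‑2,5‑bis[4‑(benzyloxy)‑3‑methoxyphenyl]‑3,4‑dimethyltetrahydrofuran‑2‑ol (anomers) | COc1cc(C2(O)O[C@@H](c3ccc(OCc4ccccc4)c(OC)c3)[C@@H](C)[C@@H]2C)ccc1OCc1ccccc1
F0 | step 3 | none | none
F3 | step 1 | [4‑(benzyloxy)‑3‑methoxyphenyl]methanol | COc1cc(CO)ccc1OCc1ccccc1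
A1 | alternative 1 | (3S,4R,5R)‑5‑[4‑(benzyloxy)‑3‑methoxyphenyl]‑3‑hydroxy‑3,4‑dimethyldihydrofuran‑2(3H)‑one | O=C1O[C@@H](c2ccc(OCc3ccccc3)c(OC)c2)[C@@H](C)[C@]1(C)O
A2 | alternative 1 | (3S,4R,5R)‑2,5‑bis[4‑(benzyloxy)‑3‑methoxyphenyl]‑3,4‑dimethyltetrahydrofuran‑2,3‑diol (anomers) | COc1cc(C2(O)O[C@@H](c3ccc(OCc4ccccc4)c(OC)c3)[C@@H](C)[C@]2(C)O)ccc1OCc1ccccc1
A3 | alternative 2 | 2,5‑bis[4‑(benzyloxy)‑3‑methoxyphenyl]‑3,4‑dimethylfuran | Cc1c(-c2ccc(OCc3ccccc3)c(OC)c2)oc(-c2ccc(OCc3ccccc3)c(OC)c2)c1C
A4 | alternative 2 | (2R,3S,4R,5S)‑2,5‑bis[4‑(benzyloxy)‑3‑methoxyphenyl]‑3,4‑dimethyltetrahydrofuran (meso, all‑cis) | COc1cc([C@H]2O[C@@H](c3ccc(OCc4ccccc4)c(OC)c3)[C@@H](C)[C@H]2C)ccc1OCc1ccccc1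
A5 | alternative 3 | (1R)‑1‑[4‑(benzyloxy)‑3‑methoxyphenyl]‑1‑[(tert‑butyldimethylsilyl)oxy]propan‑2‑one | CC(=O)[C@H](O[Si](C)(C)C(C)(C)C)c1ccc(OCc2ccccc2)c(OC)c1
A6 | alternative 3 | (3S,4R)‑1,4‑bis[4‑(benzyloxy)‑3‑methoxyphenyl]‑4‑[(tert‑butyldimethylsilyl)oxy]‑3‑hydroxy‑2,3‑dimethylbutan‑1‑one (C2 epimers) | COc1cc(C(=O)C(C)[C@](C)(O)[C@H](O[Si](C)(C)C(C)(C)C)c2ccc(OCc3ccccc3)c(OC)c2)ccc1OCc1ccccc1
A7 | alternative 3 | (2R,3S)‑2,5‑bis[4‑(benzyloxy)‑3‑methoxyphenyl]‑3,4‑dimethyl‑2,3‑dihydrofuran‑3‑ol | COc1cc([C@H]2OC(c3ccc(OCc4ccccc4)c(OC)c3)=C(C)[C@]2(C)O)ccc1OCc1ccccc1
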